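## Analysis of the target

- The target is a fully O-methylated flavone, C22H24O9. Rings A and C form a 4H-chromen-4-one with methoxy groups at C5, C7 and C8 and hydrogen at C6. C2 carries a 2,3,4,5-tetramethoxyphenyl ring B whose only hydrogen is at C6'.
- There is no stereocentre and no stereogenic double bond, so the problem is one of connectivity and regiochemistry only.
- The sensitive parts are the γ-pyranone of ring C, which opens under strong base and accepts nucleophiles at C2, and the seven aryl methyl ethers. Of these, the C5 ether peri to the carbonyl is the first to be lost to Lewis or Brønsted acid at high temperature.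
- The difficulty is to place seven oxygen substituents on two benzene rings without positional ambiguity. Both rings are so electron-rich that late electrophilic substitution or selective dealkylation would be hard to steer.
- The strategy rests on ring B. C2', C3', C4' and C5' are an unbroken run of four oxygen-bearing carbons, which is the carbon–oxygen array of a squaric acid diester. C1' (bearing carbon) and C6' (bearing hydrogen) correspond to the two carbons of a monosubstituted alkyne.
- Ring B can therefore be assembled from a four-membered ring and an alkyne instead of being oxygenated step by step. The alkyne substituent becomes the one-carbon handle that ends up as C2 of the flavone.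
- Ring A corresponds to a symmetrical tetramethoxybenzene whose two open positions are equivalent, so it can be acylated without a regiochemical question at carbon.

## Retrosynthetic reasoning

**Ring C.** In flavone 15 the O1–C2 bond and the C2=C3 unsaturation are removed, which leads through flavanone 14 to the 2'-hydroxychalcone 13. This cut leaves both aromatic rings complete with all seven methyl ethers, so nothing has to be adjusted once the base-sensitive pyranone exists. Forward, the phenol of 13 must add to the enone β-carbon in the 6-endo sense and the flavanone must lose two hydrogens without halogenation of either ring.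

**Union of the two halves.** Chalcone 13 is cut at its olefin (C2–C3 of the flavone) into aldehyde 9, which brings ring B and C2, and ketone 12, which brings ring A, C4 and C3. The cut is convergent, and only 12 can enolise, so there is no cross-selectivity problem. Joining at the aldehyde oxidation level is preferred to a carbonylative union through an arylalkyne. That would cost a homologation of 9 and a halogenated ring A phenol whose regiochemistry is harder to secure than that of 12. Forward, the enolate of the hindered ketone 12 has to add to an ortho-substituted aldehyde and dehydrate.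

**Ring A ketone.** Ketone 12 is cut at C4–C4a to give 1,2,3,5-tetramethoxybenzene 10, through the tetramethoxy ketone 11. Because the two free positions of 10 are related by symmetry, the acylation cannot go to a wrong carbon. The only decision left is which ortho ether of 11 is cleaved; it must be the one flanked by a second ether, which becomes the C8a oxygen.

**Functional group adjustments on ring B.** The formyl group of 9 is traced to the diethyl acetal 8. The methyl groups on the C2' and C5' oxygens are removed to give hydroquinone 7, which is taken back to quinone 6. This exposes the para pair of oxygens as quinone carbonyls, the form in which the ring-forming step delivers them. Forward, this requires reduction and double O-methylation under conditions that keep the acetal, then mild hydrolysis.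

**Key disconnection.** In quinone 6 the ring bond C1'–C2' is cut and C2' is reconnected to C5'. This contracts the six-membered ring to the alkynyl cyclobutenone 4, through vinylketene 5. It is the one cut that turns the four contiguous oxygens into a ready-made C4O4 unit. Any disconnection on an intact benzene ring would instead demand successive oxygenations of an arene. Two steps then give all six ring carbons, the four oxygens and the side-chain carbon in their final relative positions. Forward, the four-membered ring must open with the alkyne turned toward the ketene, and closure must give the six- and not the five-membered ring.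

**Precursor.** Cyclobutenone 4 is cut between the carbinol carbon (C5') and the alkyne carbon (C6'). The pieces are dimethyl squarate 1 and the lithium alkynide 3 made from alkyne 2. The two carbonyl groups of 1 are equivalent, so the only forward requirements are 1,2-addition and a stop after one addition.

## Alternatives that were turned down

**Alternative 1: isoxazole as a masked 1,3-diketone.**
- Disconnection: ring C is traced to a 1,3-diketone stored as 3-[2-(benzyloxy)-3,4,6-trimethoxyphenyl]-5-(2,3,4,5-tetramethoxyphenyl)isoxazole A1. A1 is cut into 2-(benzyloxy)-3,4,6-trimethoxybenzaldehyde oxime A2 and 1-ethynyl-2,3,4,5-tetramethoxybenzene A3.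
- Forward key step: PhI(OAc)2 oxidises A2 to its nitrile oxide, which adds across the triple bond of A3. This joins the future C4 to C3 and places oxygen on the future C2.
- For: the union is convergent and runs near room temperature. Terminal alkynes give 3,5-disubstituted isoxazoles reliably, and a nitrile oxide with two ortho substituents dimerises slowly. On mildness it is stronger than a thermolysis at about 140 °C.
- Against: it takes ring B for granted. A3 is reached only from an aldehyde such as 9 plus a one-carbon homologation. A2 needs a ring A aldehyde in which one particular oxygen is benzylated and not methylated. After A1 there remain reductive N–O cleavage, hydrolysis of the enaminone, debenzylation and cyclodehydration. The iodine oxidant also meets two very electron-rich arenes.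
- Comparison: it is about four steps longer. The chosen route builds the ring that this alternative presupposes and closes ring C in two steps from 9.

**Alternative 2: propargyl ether Claisen shift to a flavene.**
- Disconnection: the C4–C4a and O1–C2 bonds are traced to 1,2,5-trimethoxy-3-{[1-(2,3,4,5-tetramethoxyphenyl)prop-2-yn-1-yl]oxy}benzene A5.
- Forward key step: heating A5 in a high-boiling aniline solvent causes a [3,3] shift to the only free ortho position. Enolisation, a 1,5-hydrogen shift and an oxa-six-electron electrocyclisation then give racemic 5,7,8-trimethoxy-2-(2,3,4,5-tetramethoxyphenyl)-2H-chromene A4.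
- For: the C4–C4a bond is formed with built-in regiocontrol and without acyl chemistry. As a neutral thermal cascade it matches the chosen key step in character.
- Against: A4 is at the wrong oxidation level. C4 has to become a carbonyl and C2 has to lose its hydrogen, a four-electron oxidation next to two oxidisable rings. A5 is a secondary ether that is both benzylic and propargylic on a very electron-rich aryl group, so it is prone to ionisation when made and when heated. Ring B is again presupposed.
- Comparison: the chosen endgame reaches the flavone oxidation level directly and needs no ether of that lability.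

**Alternative 3: ring A by Claisen closure on a pyranone.**
- Disconnection: the C4a–C5 bond of ring A is cut, leading to methyl 4-methoxy-3-oxo-4-[4-oxo-6-(2,3,4,5-tetramethoxyphenyl)-4H-pyran-2-yl]butanoate A7.
- Forward key step: Mg(OMe)2 forms the dienolate of A7. C4a attacks the ester carbonyl, and enolisation gives 5,7-dihydroxy-8-methoxy-2-(2,3,4,5-tetramethoxyphenyl)-4H-chromen-4-one A6.
- For: ring A is built with its oxygens coming from chain carbonyls, so the 5,7,8 pattern is fixed by the chain. No ether has to be cleaved selectively. On that one point it is cleaner than the chosen ring A, which relies on a selective ortho demethylation.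
- Against: A7 is a sensitive polycarbonyl compound that takes several steps to make. Aldol closure, O-acylation and lactonisation compete with the wanted C-acylation. A6 still needs two methylations, one at the chelated C5 hydroxyl. Ring B is presupposed once more.
- Comparison: the chosen route takes ring A from a symmetrical arene in one step and spends its effort on ring B, which has no equally simple source in any of the three alternatives.

Key step: step 2

Assumption: 1,2,3,5-tetramethoxybenzene (10) is taken as a catalogue compound; the target is achiral, so no stereochemical assumption is needed.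

## Route

Step 1
Reactants: 1 dimethyl squarate (3,4-dimethoxycyclobut-3-ene-1,2-dione); 2 3,3-diethoxyprop-1-yne
Product: 4 racemic 4-(3,3-diethoxyprop-1-yn-1-yl)-4-hydroxy-2,3-dimethoxycyclobut-2-en-1-one, via lithium 3,3-diethoxyprop-1-yn-1-ide 3 (not isolated)
Conditions: 2, n-BuLi, THF, −78 °C; then 1, THF, −78 °C; aq NH4Cl quench at −78 °C
Reagents that add atoms: none
Why: 1,2-Addition of a lithium alkynide to one of the two equivalent ketone carbonyls of a squaric ester; the vinylogous ester carbons are much less electrophilic and the alkoxide formed deactivates the second carbonyl, so mono-addition should dominate. The carbinol carbon is formed as a racemate and is erased in step 2.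

Step 2
Reactants: 4 racemic 4-(3,3-diethoxyprop-1-yn-1-yl)-4-hydroxy-2,3-dimethoxycyclobut-2-en-1-one
Product: 6 2-(diethoxymethyl)-5,6-dimethoxycyclohexa-2,5-diene-1,4-dione, via alkynyl vinylketene 5 (not isolated)
Conditions: p-xylene (degassed, about 0.02 M), reflux, Ar
Reagents that add atoms: none
Why: Heat causes conrotatory four-electron opening of the cyclobutenone between the carbonyl carbon and the carbinol carbon; the hydroxyl donor rotates outward, so the alkyne lies cis to the ketene in 5. The ketene carbon (future C2') then bonds to the remote alkyne carbon (future C1', bearing the acetal), closing the six-membered ring as an aromatic diradical with an oxygen-centred and a ring-carbon radical, and transfer of the hydroxyl hydrogen to that ring carbon (C6') gives quinone 6. The closest known reaction type is the Moore rearrangement of 4-alkynyl-4-hydroxycyclobutenones from squaric esters to 1,4-benzoquinones. The ring closes by ketene-carbon to alkyne-terminus bond formation within an enyne-ketene, endo with respect to the alkyne and related to the Myers–Saito cyclisation. No stereocentre is created and the carbinol stereocentre of 4 disappears. The step needs six- over five-membered closure, which would give an alkylidenecyclopentenedione through a vinyl radical; the sp3 acetal carbon on the alkyne offers that radical no stabilisation, which should favour the quinone. Dilution and exclusion of oxygen are meant to suppress bimolecular reactions of the ketene.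

Step 3
Reactants: 6 2-(diethoxymethyl)-5,6-dimethoxycyclohexa-2,5-diene-1,4-dione
Product: 8 1-(diethoxymethyl)-2,3,4,5-tetramethoxybenzene, via hydroquinone 7 (not isolated)
Conditions: Na2S2O4, Bu4NBr (cat.), THF/H2O, rt, Ar; then aq KOH, Me2SO4, rt
Reagents that add atoms: dimethyl sulfate, COS(=O)(=O)OC
Why: Dithionite reduces the quinone to hydroquinone 7, and both phenoxides are then methylated in the same flask by Williamson alkylation under phase transfer (one-pot reductive methylation). The basic medium keeps the acetal intact and excess dithionite guards against re-oxidation.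

Step 4
Reactants: 8 1-(diethoxymethyl)-2,3,4,5-tetramethoxybenzene
Product: 9 2,3,4,5-tetramethoxybenzaldehyde
Conditions: 1 M HCl, THF, rt
Reagents that add atoms: water, O
Why: Acid-catalysed acetal hydrolysis; the oxocarbenium ion is stabilised by the electron-rich ring, so dilute acid at room temperature should suffice and the aryl methyl ethers are not touched.

Step 5
Reactants: 10 1,2,3,5-tetramethoxybenzene
Product: 12 1-(2-hydroxy-3,4,6-trimethoxyphenyl)ethan-1-one, via 2,3,4,6-tetramethoxyacetophenone 11 (not isolated)
Conditions: AcCl, AlCl3 (excess), Et2O, 0 °C to rt; ice/aq HCl work-up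
Reagents that add atoms: acetyl chloride, CC(Cl)=O
Why: Friedel–Crafts acetylation can occur only at the two symmetry-equivalent free positions of 10 and gives 11. AlCl3 chelated to the ketone then cleaves an ortho methyl ether, preferentially the one flanked by a second methoxy group, which is twisted out of the ring plane and more basic; this is the known behaviour of such ketones. The product stays as its aluminium chelate until work-up, which should stop further demethylation.

Step 6
Reactants: 9 2,3,4,5-tetramethoxybenzaldehyde; 12 1-(2-hydroxy-3,4,6-trimethoxyphenyl)ethan-1-one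
Product: 13 (E)-1-(2-hydroxy-3,4,6-trimethoxyphenyl)-3-(2,3,4,5-tetramethoxyphenyl)prop-2-en-1-one
Conditions: KOH (50% aq), EtOH, rt; then dilute HCl
Reagents that add atoms: none
Why: Claisen–Schmidt condensation; 9 has no α-hydrogen and 12 is the only enolisable partner, and E1cB dehydration gives the conjugated (E)-enone as the thermodynamic isomer. Any flavanone 14 formed alongside converges in step 7.

Step 7
Reactants: 13 (E)-1-(2-hydroxy-3,4,6-trimethoxyphenyl)-3-(2,3,4,5-tetramethoxyphenyl)prop-2-en-1-one
Product: 15 5,7,8-trimethoxy-2-(2,3,4,5-tetramethoxyphenyl)-4H-chromen-4-one (the target), via racemic flavanone 14 (not isolated)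
Conditions: I2 (10 mol %), DMSO, 130 °C
Reagents that add atoms: none
Why: Iodine-catalysed oxidative cyclisation of a 2'-hydroxychalcone: 6-endo oxa-Michael addition of the phenol gives flavanone 14, α-iodination and loss of HI introduce the C2–C3 double bond, and DMSO re-oxidises HI to I2. Keeping iodine catalytic limits iodination of the electron-rich rings.

## Compound list

1 | dimethyl squarate (3,4-dimethoxycyclobut-3-ene-1,2-dione) | COC1=C(OC)C(=O)C1=O | starting material
2 | 3,3-diethoxyprop-1-yne | CCOC(OCC)C#C | starting material
3 | lithium 3,3-diethoxyprop-1-yn-1-ide | [Li]C#CC(OCC)OCC | intermediate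
4 | racemic 4-(3,3-diethoxyprop-1-yn-1-yl)-4-hydroxy-2,3-dimethoxycyclobut-2-en-1-one | CCOC(OCC)C#CC1(O)C(OC)=C(OC)C1=O | intermediate
5 | (3Z)-7,7-diethoxy-4-hydroxy-2,3-dimethoxyhepta-1,3-dien-5-yn-1-one (alkynyl vinylketene) | CCOC(OCC)C#C/C(O)=C(OC)\C(OC)=C=O | intermediate
6 | 2-(diethoxymethyl)-5,6-dimethoxycyclohexa-2,5-diene-1,4-dione | CCOC(OCC)C1=CC(=O)C(OC)=C(OC)C1=O | intermediate
7 | 2-(diethoxymethyl)-5,6-dimethoxybenzene-1,4-diol | CCOC(OCC)c1cc(O)c(OC)c(OC)c1O | intermediate
8 | 1-(diethoxymethyl)-2,3,4,5-tetramethoxybenzene | CCOC(OCC)c1cc(OC)c(OC)c(OC)c1OC | intermediate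
9 | 2,3,4,5-tetramethoxybenzaldehyde | COc1cc(C=O)c(OC)c(OC)c1OC | intermediate
10 | 1,2,3,5-tetramethoxybenzene | COc1cc(OC)c(OC)c(OC)c1 | starting material
11 | 1-(2,3,4,6-tetramethoxyphenyl)ethan-1-one (2,3,4,6-tetramethoxyacetophenone) | CC(=O)c1c(OC)cc(OC)c(OC)c1OC | intermediate
12 | 1-(2-hydroxy-3,4,6-trimethoxyphenyl)ethan-1-one | CC(=O)c1c(OC)cc(OC)c(OC)c1O | intermediate
13 | (E)-1-(2-hydroxy-3,4,6-trimethoxyphenyl)-3-(2,3,4,5-tetramethoxyphenyl)prop-2-en-1-one | COc1cc(/C=C/C(=O)c2c(O)c(OC)c(OC)cc2OC)c(OC)c(OC)c1OC | intermediate
14 | racemic 5,7,8-trimethoxy-2-(2,3,4,5-tetramethoxyphenyl)chroman-4-one | COc1cc(C2CC(=O)c3c(OC)cc(OC)c(OC)c3O2)c(OC)c(OC)c1OC | intermediate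
15 | 5,7,8-trimethoxy-2-(2,3,4,5-tetramethoxyphenyl)-4H-chromen-4-one | COc1cc(-c2cc(=O)c3c(OC)cc(OC)c(OC)c3o2)c(OC)c(OC)c1OC | target

## Step count and least certain steps

Total step count: 7. Longest linear sequence: 6 steps (steps 1, 2, 3, 4, 6 and 7, from 1 and 2). The ring A branch contributes one step (step 5) before the union.

**Step 2 (key step).**
- What may go wrong: the ketene may close onto the near alkyne carbon and give the five-membered ring. After six-ring closure, the ring-carbon radical at C6' may abstract a hydrogen from an ethoxy CH2 of the neighbouring acetal (a 1,5-transfer) instead of receiving the hydroxyl hydrogen. The ketene may also be lost to bimolecular reactions if the solution is too concentrated.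
- Fallback, with no radical intermediate: it sets out from 1 and 2 and comes back at hydroquinone 7. Hydrostannylation of 2 (Bu3SnH, cat. AIBN, 90 °C) gives tributyl[(E)-3,3-diethoxyprop-1-en-1-yl]stannane F1. Tin–lithium exchange with n-BuLi in THF at −78 °C gives (E)-(3,3-diethoxyprop-1-en-1-yl)lithium F2. Addition of F2 to 1 gives racemic 4-[(E)-3,3-diethoxyprop-1-en-1-yl]-4-hydroxy-2,3-dimethoxycyclobut-2-en-1-one F3. Heating F3 in toluene opens the four-membered ring, and six-electron electrocyclisation and enolisation give 7 directly. It is methylated as in the second half of step 3.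

**Step 7.**
- What may go wrong: electrophilic iodination at C6 of ring A or C6' of ring B, loss of the C5 methyl ether to HI at 130 °C, or a stall at the flavanone stage.
- Fallback (Baker–Venkataraman sequence): it sets out from 9 and 12 and comes back at 15. Pinnick oxidation of 9 (NaClO2, NaH2PO4, 2-methylbut-2-ene) gives 2,3,4,5-tetramethoxybenzoic acid F4. (COCl)2 with catalytic DMF gives 2,3,4,5-tetramethoxybenzoyl chloride F5. Acylation of 12 in pyridine gives 2-acetyl-3,5,6-trimethoxyphenyl 2,3,4,5-tetramethoxybenzoate F6. KOH in pyridine at 50 °C effects the acyl shift to 1-(2-hydroxy-3,4,6-trimethoxyphenyl)-3-(2,3,4,5-tetramethoxyphenyl)propane-1,3-dione F7. H2SO4 in AcOH closes F7 to 15.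

**Step 5.**
- What may go wrong: cleavage of the other ortho ether, which would lead to the 5,6,7-isomer series, or cleavage of more than one ether.
- Fallback, with the hydroxyl in place before acylation: it sets out from 3-bromo-4,5-dimethoxybenzaldehyde F8 and comes back at 12. Baeyer–Villiger (Dakin-type) oxidation with mCPBA in CH2Cl2, then aqueous KOH, gives 3-bromo-4,5-dimethoxyphenol F9. MeI and K2CO3 in acetone give 1-bromo-2,3,5-trimethoxybenzene F10. Bromine–lithium exchange (n-BuLi, THF, −78 °C), B(OMe)3 and then H2O2/NaOH give 2,3,5-trimethoxyphenol F11. AcOH with BF3·OEt2 at 80 °C acylates the only free ortho position, through the boron chelate, to give 12.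

**Step 3.**
- What may go wrong: premature loss of the acetal in the weakly acidic dithionite phase, re-oxidation of the hydroquinone by air before both oxygens are alkylated, or incomplete methylation of the hindered C2' hydroxyl.
- Fallback, with the order of operations reversed: it sets out from 6 and comes back at 9, bypassing 8. After Na2S2O4 reduction of 6, the acetal is deliberately hydrolysed with dilute HCl to 2,5-dihydroxy-3,4-dimethoxybenzaldehyde F12. The formyl group makes F12 less prone to oxidation. MeI and K2CO3 in DMF at 50 °C then give 9.

## Further compounds

F1 | step 2 | tributyl[(E)-3,3-diethoxyprop-1-en-1-yl]stannane | CCCC[Sn](CCCC)(CCCC)/C=C/C(OCC)OCC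
F2 | step 2 | (E)-(3,3-diethoxyprop-1-en-1-yl)lithium | [Li]/C=C/C(OCC)OCC
F3 | step 2 | racemic 4-[(E)-3,3-diethoxyprop-1-en-1-yl]-4-hydroxy-2,3-dimethoxycyclobut-2-en-1-one | CCOC(OCC)/C=C/C1(O)C(OC)=C(OC)C1=O
F4 | step 7 | 2,3,4,5-tetramethoxybenzoic acid | COc1cc(C(O)=O)c(OC)c(OC)c1OC
F5 | step 7 | 2,3,4,5-tetramethoxybenzoyl chloride | COc1cc(C(Cl)=O)c(OC)c(OC)c1OC
F6 | step 7 | 2-acetyl-3,5,6-trimethoxyphenyl 2,3,4,5-tetramethoxybenzoate | CC(=O)c1c(OC)cc(OC)c(OC)c1OC(=O)c1cc(OC)c(OC)c(OC)c1OC
F7 | step 7 | 1-(2-hydroxy-3,4,6-trimethoxyphenyl)-3-(2,3,4,5-tetramethoxyphenyl)propane-1,3-dione | COc1cc(C(=O)CC(=O)c2c(O)c(OC)c(OC)cc2OC)c(OC)c(OC)c1OC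
F8 | step 5 | 3-bromo-4,5-dimethoxybenzaldehyde | COc1cc(C=O)cc(Br)c1OC
F9 | step 5 | 3-bromo-4,5-dimethoxyphenol | COc1cc(O)cc(Br)c1OC
F10 | step 5 | 1-bromo-2,3,5-trimethoxybenzene | COc1cc(OC)c(OC)c(Br)c1
F11 | step 5 | 2,3,5-trimethoxyphenol | COc1cc(O)c(OC)c(OC)c1
F12 | step 3 | 2,5-dihydroxy-3,4-dimethoxybenzaldehyde | O=Cc1cc(O)c(OC)c(OC)c1O
A1 | alternative 1 | 3-[2-(benzyloxy)-3,4,6-trimethoxyphenyl]-5-(2,3,4,5-tetramethoxyphenyl)isoxazole | COc1cc(OC)c(-c2cc(-c3cc(OC)c(OC)c(OC)c3OC)on2)c(OCc2ccccc2)c1OC
A2 | alternative 1 | (E)-2-(benzyloxy)-3,4,6-trimethoxybenzaldehyde oxime | COc1cc(OC)c(/C=N/O)c(OCc2ccccc2)c1OC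
A3 | alternative 1 | 1-ethynyl-2,3,4,5-tetramethoxybenzene | C#Cc1cc(OC)c(OC)c(OC)c1OC
A4 | alternative 2 | racemic 5,7,8-trimethoxy-2-(2,3,4,5-tetramethoxyphenyl)-2H-chromene | COc1cc(OC)c2c(c1OC)OC(c1cc(OC)c(OC)c(OC)c1OC)C=C2
A5 | alternative 2 | racemic 1,2,5-trimethoxy-3-{[1-(2,3,4,5-tetramethoxyphenyl)prop-2-yn-1-yl]oxy}benzene | C#CC(Oc1cc(OC)cc(OC)c1OC)c1cc(OC)c(OC)c(OC)c1OC
A6 | alternative 3 | 5,7-dihydroxy-8-methoxy-2-(2,3,4,5-tetramethoxyphenyl)-4H-chromen-4-one | COc1c(O)cc(O)c2c(=O)cc(-c3cc(OC)c(OC)c(OC)c3OC)oc12
A7 | alternative 3 | racemic methyl 4-methoxy-3-oxo-4-[4-oxo-6-(2,3,4,5-tetramethoxyphenyl)-4H-pyran-2-yl]butanoate | COC(=O)CC(=O)C(OC)c1cc(=O)cc(-c2cc(OC)c(OC)c(OC)c2OC)o1
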